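What does doubling the free catalyst do to the rate of making target at a fixed conversion, and what does more reagent do?

| flask | starting material | reagent | capture agent | free catalyst | remark |
|---|---|---|---|---|---|
| Saturday's | 0.80 M | 0.76 M | 0.016 M | 0.31 mM | run made earlier |
| Friday's | 0.80 M | 0.76 M | 0.016 M | 1.2 mM | run made earlier |
| Monday's | 1.2 M | 0.76 M | 0.016 M | 0.62 mM | run made earlier |
| flask | 0.80 M | 0.760 M | 0.0160 M | 0.62 mM |  |

| run | time / h | target / % | starting material / % |
|---|---|---|---|
| Saturday's | 0.167 | 2 | 98 |
| Saturday's | 0.500 | 0 | 94 |
| Saturday's | 0.833 | 5 | 95 |
| Saturday's | 1.33 | 9 | 94 |
| Saturday's | 2.00 | 12 | 93 |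
| Saturday's | 2.50 | 12 | 91 |
| Saturday's | 3.00 | 14 | 84 |
| Friday's | 0.417 | 14 | 86 |
| Friday's | 0.833 | 23 | 75 |
| Friday's | 1.33 | 32 | 70 |
| Friday's | 1.50 | 35 | 64 |
| Friday's | 2.00 | 37 | 59 |
| Friday's | 2.50 | 43 | 59 |
| Friday's | 3.00 | 42 | 59 |
| Monday's | 0.250 | 1 | 94 |
| Monday's | 0.833 | 11 | 89 |
| Monday's | 1.33 | 12 | 90 |
| Monday's | 2.00 | 14 | 86 |
| Monday's | 3.00 | 18 | 83 |

(standard deviation of a reading: 2 percentage points)

- the earlier runs were read with a standard deviation of 2 percentage points
- no earlier run changes the charge of reagent; that part of a forecast is a guess

- apparent order in reagent when 5.0% of the starting material are converted (percent change of the rate of making target for one percent more reagent charged)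
- factor on the rate of making target when 5.0% of the starting material are converted if free catalyst is charged twice over

Examiner: what do the runs show most plainly? Friday's readings level off, with target at 43% and 42% at the last two while starting material still reads 59%, so I read the catalyst as dying.

Examiner: how do you put a number on that? In Friday's run capture agent was charged in excess of catalyst, so I assume that each round carries the same small chance of loss and define the catalyst's capacity, the turnover number, as target finally made per catalyst charged, which Friday's plateau reads as 283 at this [capture agent].

Examiner: and the new flask? Reaching 5.0% costs each catalyst on average 64.5 rounds, which by that capacity I reckon leaves 77.2% alive, whereas twice the charge spends half as many rounds per catalyst and by the same reckoning leaves 88.6%.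

Examiner: so why isn't the factor plain 2? Comparing at equal conversion rather than equal time, I take the rate as proportional to living catalyst, so my factor is 2.29. On reagent, the earlier runs were charged alike, at 0.76 M, so I commit to no number.

The forecast gave 2.7 for the doubling, higher than my figure, and 0.5 for the reagent, which it called a guess; of its order in catalyst it said “It could be a partly second-order catalyst, or a small part of it being lost”.

    reagent + free catalyst → catalyst intermediate A (k = 200 /M/min)
    starting material + catalyst intermediate A ⇌ catalyst intermediate B (K = 3.00 /M, k = 700 /M/min)
    catalyst intermediate B → by-product + catalyst intermediate C (k = 9.00 /min)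
    catalyst intermediate C ⇌ free catalyst + target (K = 51.0 M, k = 27.0 /min)
    capture agent + catalyst intermediate C → trapped intermediate (k = 5.50 /M/min)

The flask gives an apparent order in reagent of 0.036 and a factor of 2.26 for the doubling. At 0.300 h it holds 5.91% target and 24.7% of its catalyst as trapped intermediate, where target over capacity gives 26.9%. Monday's run, at the same [capture agent], is reckoned by that capacity to level off near 14.6% of its starting material, and its last reading, at 3.00 h, stood at 18%, a gap of 3.4 percentage points against a scatter of 2 points.

The numbers in the tables were computed for an exercise; scatter was added.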